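Numbering: chain C1 (CH2OAc) to C9, ring C1'–C6'. The hardest point is the lone C1'–H stereocentre. It is allylic, wedged between quaternary C6' and the non-conjugated, less stable C2'(Me)=C3'H alkene, and CH2CH2 spacers isolate it from both chain alkenes, so no stereo-element can control another.
Cuts: C3–C4 (homoallyl Grignard reagent + but-2-yne-1,4-diol); C7–C8 and C7–CH3 at one carbon (C4–C7 is a ring-opened 2,3-dihydrofuran); C1'–C9 ([3,3] shift); C1'=C2' and C5'–C6' (isobutyraldehyde + ethyl vinyl ketone).
Enabling feature: C3'=C2'(Me)–C1'(H)–C9H2–C8 is the γ,δ-unsaturated carbonyl retron of a Claisen rearrangement once C8 is an amide carbon. C3' is a plain =CH in the target, so it can carry and then lose a carbinol centre that an enone reduction sets easily.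
Forward: ring (step 1), C3'–OH (2), O-to-C transfer (3), C8 to CH2I (4, 5), three-component union of alkyl iodide, dihydrofuran and MeI (6), bromide (7), anti-carbomagnesiation of butynediol (8), acetylation (9). No protecting groups and no terpene building block are used.
Stereochemistry: C1' comes from the CBS catalyst, relayed suprafacially by the [3,3] shift. 6E comes from inversion at the sp2 carbon in a Cu-to-C 1,2-shift plus retentive methylation. 2E (chain cis to C1) comes from alkoxide-directed anti addition.

Key step: step 3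

Remark: the SMILES is read as (2E,6E,1'S). Protons delivered on aqueous work-up are counted as coming from water, so metal alkoxides and carbon–metal bonds end as metal hydroxides.

Step 1
Reactants: 1 isobutyraldehyde (2-methylpropanal); 2 ethyl vinyl ketone (pent-1-en-3-one)
Product: 4 2,4,4-trimethylcyclohex-2-en-1-one, via 2,2-dimethyl-5-oxoheptanal 3 (not isolated)
Conditions: cat. H2SO4, toluene, 45 °C then reflux, Dean–Stark
Reagents that add atoms: none
Why: Acid-catalysed Robinson-type annulation (Michael addition of the enol of 1 to 2, then aldol condensation of keto aldehyde 3 through its ethyl-side enol, the only mode that gives an unstrained ring) is established for α,α-disubstituted aldehydes plus vinyl ketones and creates no stereocentre.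

Step 2
Reactants: 4 2,4,4-trimethylcyclohex-2-en-1-one
Product: 5 (1R)-2,4,4-trimethylcyclohex-2-en-1-ol
Conditions: (S)-Me-CBS (10 mol %), BH3·SMe2, THF, −20 °C; then MeOH, aqueous work-up
Reagents that add atoms: none
Why: Corey–Bakshi–Shibata reduction: the α-methylated vinyl arm of 4 plays the large group and C6H2 the small one, as aryl versus methyl in the standard model, so the (S)-catalyst should deliver hydride to the face that gives the (R)-carbinol (C3' in target numbering), and 2-substituted cyclohexenones are a favourable substrate class for clean 1,2-reduction.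

Step 3
Reactants: 5 (1R)-2,4,4-trimethylcyclohex-2-en-1-ol
Product: 7 N,N-dimethyl-2-[(1S)-2,6,6-trimethylcyclohex-2-en-1-yl]acetamide, via ketene N,O-acetal 6 (not isolated)
Conditions: MeC(OMe)2NMe2 (4 equiv), xylenes, 140 °C, MeOH distilled off
Reagents that add atoms: N,N-dimethylacetamide dimethyl acetal, CC(OC)(OC)N(C)C
Why: Exchange of the carbinol into the amide acetal and loss of two MeOH gives ketene N,O-acetal 6, which undergoes a concerted [3,3]-sigmatropic shift (Eschenmoser–Claisen rearrangement); the closest known reaction type is the amide-acetal Claisen rearrangement of substituted cyclohex-2-enols, which forms C–C bonds at or next to quaternary carbons with 1,3-chirality transfer. No ring is closed; the six-atom transition state (O–C3'–C2'–C1'···CH2=C) spans one face of the existing ring. The new C1' stereocentre is controlled only by the C3'–O centre: C9 must bond to C1' on the face from which the C–O bond departs (suprafacial), so (R)-5 should give (S)-7 while the carbinol centre is erased. The position of the alkene and of the new C–C bond is fixed by the mechanism, since C2'=C3' can form only where oxygen leaves and C9 can reach only C1', which avoids the α/β/γ alkene mixtures of cationic or enolate routes. The step also needs the [3,3] shift to outrun ionisation or elimination to the cyclohexadiene, which the neutral, acid-free medium and the irreversible formation of the amide C=O should secure. The C2' methyl helps through A(1,2) strain that holds the C3'–O bond pseudoaxial, the geometry needed for overlap, and in that half-chair the C6' methyl on the reacting face is pseudoequatorial and leaves C1' reachable.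

Step 4
Reactants: 7 N,N-dimethyl-2-[(1S)-2,6,6-trimethylcyclohex-2-en-1-yl]acetamide
Product: 8 2-[(1S)-2,6,6-trimethylcyclohex-2-en-1-yl]ethan-1-ol
Conditions: LiEt3BH (2.5 equiv), THF, 0 °C to rt; then H2O
Reagents that add atoms: none
Why: Lithium triethylborohydride reduces tertiary N,N-dimethylamides with C–N cleavage to primary alcohols rather than amines, the isolated trisubstituted alkene is inert, and C1' is β to the carbonyl, so it cannot epimerise.

Step 5
Reactants: 8 2-[(1S)-2,6,6-trimethylcyclohex-2-en-1-yl]ethan-1-ol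
Product: 9 (6S)-6-(2-iodoethyl)-1,5,5-trimethylcyclohex-1-ene
Conditions: I2, PPh3, imidazole, CH2Cl2, 0 °C to rt
Reagents that add atoms: iodine, II
Why: Appel-type iodination is an SN2 displacement at an unhindered primary carbinol under buffered, non-acidic conditions, which leaves the acid-sensitive ring alkene and C1' untouched.

Step 6
Reactants: 9 (6S)-6-(2-iodoethyl)-1,5,5-trimethylcyclohex-1-ene; 10 2,3-dihydrofuran
Product: 15 (3E)-4-methyl-6-[(1S)-2,6,6-trimethylcyclohex-2-en-1-yl]hex-3-en-1-ol, via alkyllithium 11 (not isolated), via 5-lithio-2,3-dihydrofuran 12 (not isolated), via mixed lithium cuprate 13 (not isolated), via alkenylcopper alkoxide 14 (not isolated)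
Conditions: 9, t-BuLi (2 equiv), Et2O–pentane, −78 °C; CuBr·SMe2 (1 equiv), Et2O–Me2S, −78 to −40 °C; 12 (from 10, t-BuLi, THF, −78 to 0 °C); −78 °C to rt; MeI (excess), 0 °C to rt; aq NH4Cl/NH3
Reagents that add atoms: methyl iodide, CI
Why: 1,2-Metalate rearrangement of an α-alkoxyalkenyl cuprate, a known three-component route to (E)-4-methylalk-3-en-1-ols of isoprenoid chains: in 13 the alkyl ligand migrates from Cu to C7 anti to the in-plane C–O bond (inversion at the sp2 carbon), so copper in 14 stands where the ring oxygen was, cis to C5H2, and retentive methylation gives the 6E alkene, while C1' is a spectator and 11, a pent-4-enyllithium type, has no favourable cyclisation mode.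

Step 7
Reactants: 15 (3E)-4-methyl-6-[(1S)-2,6,6-trimethylcyclohex-2-en-1-yl]hex-3-en-1-ol
Product: 16 (6S)-6-[(3E)-6-bromo-3-methylhex-3-en-1-yl]-1,5,5-trimethylcyclohex-1-ene
Conditions: CBr4, PPh3, CH2Cl2, 0 °C
Reagents that add atoms: carbon tetrabromide, BrC(Br)(Br)Br
Why: Appel bromination of a primary homoallylic alcohol proceeds by SN2 under neutral conditions without touching either trisubstituted alkene, and the bromide suits clean Grignard formation.

Step 8
Reactants: 16 (6S)-6-[(3E)-6-bromo-3-methylhex-3-en-1-yl]-1,5,5-trimethylcyclohex-1-ene; 17 but-2-yne-1,4-diol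
Product: 21 (2E)-2-{(3E)-4-methyl-6-[(1S)-2,6,6-trimethylcyclohex-2-en-1-yl]hex-3-en-1-yl}but-2-ene-1,4-diol, via Grignard reagent 18 (not isolated), via butynediol bis(chloromagnesium alkoxide) 19 (not isolated), via alkenylmagnesium chelate 20 (not isolated)
Conditions: 16, Mg, THF, rt; separately 17 (excess), MeMgCl (2 equiv per diol), THF, 0 °C; combine, CuI (10 mol %), rt to 50 °C; then aq NH4Cl
Reagents that add atoms: none
Why: Alkoxide-directed anti-carbomagnesiation of a propargylic alcoholate (trans-addition of Grignard reagents, homoallylic ones included, to but-2-yne-1,4-diol is known): the alkyl group adds to the alkyne carbon next to the directing CH2OMg group while magnesium ends on the other carbon inside the five-membered oxamagnesacycle of 20, so protonation leaves the chain cis to C1H2OH and the two CH2OH groups trans (2E), and the symmetry of 17 removes any regiochemical question.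

Step 9
Reactants: 21 (2E)-2-{(3E)-4-methyl-6-[(1S)-2,6,6-trimethylcyclohex-2-en-1-yl]hex-3-en-1-yl}but-2-ene-1,4-diol
Product: 22 (2E,6E)-3-(acetoxymethyl)-7-methyl-9-[(1S)-2,6,6-trimethylcyclohex-2-en-1-yl]nona-2,6-dien-1-yl acetate (CNP0186001.1)
Conditions: Ac2O, pyridine, DMAP (cat.), CH2Cl2, 0 °C to rt
Reagents that add atoms: acetic anhydride, CC(=O)OC(C)=O
Why: DMAP-catalysed acylation of two primary allylic alcohols runs under mildly basic conditions that cannot isomerise the alkenes or disturb C1'.

Compound list
1 | isobutyraldehyde (2-methylpropanal) | CC(C)C=O | starting material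
2 | ethyl vinyl ketone (pent-1-en-3-one) | CCC(=O)C=C | starting material
3 | 2,2-dimethyl-5-oxoheptanal | CCC(=O)CCC(C)(C)C=O | intermediate
4 | 2,4,4-trimethylcyclohex-2-en-1-one | CC1=CC(C)(C)CCC1=O | intermediate
5 | (1R)-2,4,4-trimethylcyclohex-2-en-1-ol | CC1=CC(C)(C)CC[C@H]1O | intermediate
6 | 1-(dimethylamino)ethenyl (1R)-2,4,4-trimethylcyclohex-2-en-1-yl ether (ketene N,O-acetal) | CC1=CC(C)(C)CC[C@H]1OC(=C)N(C)C | intermediate
7 | N,N-dimethyl-2-[(1S)-2,6,6-trimethylcyclohex-2-en-1-yl]acetamide | CN(C)C(=O)C[C@@H]1C(C)=CCCC1(C)C | intermediate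
8 | 2-[(1S)-2,6,6-trimethylcyclohex-2-en-1-yl]ethan-1-ol | OCC[C@@H]1C(C)=CCCC1(C)C | intermediate
9 | (6S)-6-(2-iodoethyl)-1,5,5-trimethylcyclohex-1-ene | ICC[C@@H]1C(C)=CCCC1(C)C | intermediate
10 | 2,3-dihydrofuran | C1CC=CO1 | starting material
11 | 2-[(1S)-2,6,6-trimethylcyclohex-2-en-1-yl]ethyllithium | [Li]CC[C@@H]1C(C)=CCCC1(C)C | intermediate
12 | 5-lithio-2,3-dihydrofuran | [Li]C1=CCCO1 | intermediate
13 | lithium (4,5-dihydrofuran-2-yl){2-[(1S)-2,6,6-trimethylcyclohex-2-en-1-yl]ethyl}cuprate | [Li+].O1CCC=C1[Cu-]CC[C@@H]1C(C)=CCCC1(C)C | intermediate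
14 | (Z)-alkenylcopper lithium alkoxide, Cu on C7 cis to the CH2CH2OLi arm | [Li]OCC/C=C(\[Cu])CC[C@@H]1C(C)=CCCC1(C)C | intermediate
15 | (3E)-4-methyl-6-[(1S)-2,6,6-trimethylcyclohex-2-en-1-yl]hex-3-en-1-ol | OCC/C=C(\C)CC[C@@H]1C(C)=CCCC1(C)C | intermediate
16 | (6S)-6-[(3E)-6-bromo-3-methylhex-3-en-1-yl]-1,5,5-trimethylcyclohex-1-ene | BrCC/C=C(\C)CC[C@@H]1C(C)=CCCC1(C)C | intermediate
17 | but-2-yne-1,4-diol | OCC#CCO | starting material
18 | (3E)-4-methyl-6-[(1S)-2,6,6-trimethylcyclohex-2-en-1-yl]hex-3-en-1-ylmagnesium bromide | Br[Mg]CC/C=C(\C)CC[C@@H]1C(C)=CCCC1(C)C | intermediate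
19 | but-2-yne-1,4-diol bis(chloromagnesium alkoxide) | Cl[Mg]OCC#CCO[Mg]Cl | intermediate
20 | alkenylmagnesium bromide bis(alkoxide), Mg on C2 cis to the CH2O group on C3 | Cl[Mg]OC/C([Mg]Br)=C(\CC/C=C(\C)CC[C@@H]1C(C)=CCCC1(C)C)CO[Mg]Cl | intermediate
21 | (2E)-2-{(3E)-4-methyl-6-[(1S)-2,6,6-trimethylcyclohex-2-en-1-yl]hex-3-en-1-yl}but-2-ene-1,4-diol | OC/C=C(\CC/C=C(\C)CC[C@@H]1C(C)=CCCC1(C)C)CO | intermediate
22 | (2E,6E)-3-(acetoxymethyl)-7-methyl-9-[(1S)-2,6,6-trimethylcyclohex-2-en-1-yl]nona-2,6-dien-1-yl acetate | CC(=O)OC/C=C(\CC/C=C(\C)CC[C@@H]1C(C)=CCCC1(C)C)COC(C)=O | target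

Total step count: 9. Longest linear sequence: 9.

Steps most likely to fail

Step 3. Bond formation at C1', next to the quaternary carbon, may be slower than thermal elimination of the ketene N,O-acetal to a cyclohexadiene, and reversible ionisation of the allylic C–O bond could erode the chirality transfer. The fallback replaces the intramolecular [3,3] shift by an intermolecular anti-SN2' substitution. It sets out from enone 4 and comes back at alcohol 8. Reduction of 4 with (R)-Me-CBS and BH3·SMe2 should give (1S)-2,4,4-trimethylcyclohex-2-en-1-ol F1. Esterification with picolinic acid (EDC, DMAP) gives (1S)-2,4,4-trimethylcyclohex-2-en-1-yl pyridine-2-carboxylate F2. Vinylmagnesium bromide with CuBr·SMe2 (THF, −40 to 0 °C) should attack C1' anti to the chelation-activated leaving group and give (6S)-6-ethenyl-1,5,5-trimethylcyclohex-1-ene F3. 9-BBN should add only to the monosubstituted vinyl group to give the B-alkyl-9-borabicyclo[3.3.1]nonane F4, and NaOH/H2O2 then gives 8.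

Step 6. Ligand scrambling in the mixed cuprate, an incomplete 1,2-shift, or protonation of the alkenylcopper before methylation would waste the chiral alkyl group or leave the alkene without its methyl group. The fallback reverses the polarity of the ring fragment and replaces the metalate shift by a cross-coupling. It sets out from iodide 9 (with 12 made from 10) and comes back at alcohol 15. Alkylation of 12 with 9 (THF–DMPU, −30 °C to rt) gives 5-{2-[(1S)-2,6,6-trimethylcyclohex-2-en-1-yl]ethyl}-2,3-dihydrofuran F5. Nickel-catalysed coupling of its enol-ether C–O bond with MeMgBr ((Ph3P)2NiCl2 cat., toluene, reflux) replaces oxygen by methyl with retention and opens the ring to 15.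

Step 8. Addition of a primary alkyl Grignard reagent to the sparingly soluble bis-alkoxide may be too slow, the alkylcopper may decay thermally, and β-elimination from the alkenylmagnesium could lead towards an allenol. The fallback stores the geometry in an alkenyl iodide and joins the chain by an sp3–sp2 Negishi coupling. It sets out from 17 and from Grignard reagent 18 (made from 16) and comes back at diol 21. Trans-hydroalumination of 17 with Red-Al followed by I2 gives (2Z)-2-iodobut-2-ene-1,4-diol F6. TBSCl and imidazole give (2Z)-1,4-bis(tert-butyldimethylsilyloxy)-2-iodobut-2-ene F7. Transmetalation of 18 with ZnBr2 gives the alkylzinc bromide F8. PdCl2(dppf)-catalysed coupling of F7 with F8 (THF, rt) should give, with retention, the bis(tert-butyldimethylsilyl) ether of 21 F9. TBAF then gives 21.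

Further compounds
F1 | step 3 | (1S)-2,4,4-trimethylcyclohex-2-en-1-ol | CC1=CC(C)(C)CC[C@@H]1O
F2 | step 3 | (1S)-2,4,4-trimethylcyclohex-2-en-1-yl pyridine-2-carboxylate | CC1=CC(C)(C)CC[C@@H]1OC(=O)c1ccccn1
F3 | step 3 | (6S)-6-ethenyl-1,5,5-trimethylcyclohex-1-ene | C=C[C@@H]1C(C)=CCCC1(C)C
F4 | step 3 | 9-{2-[(1S)-2,6,6-trimethylcyclohex-2-en-1-yl]ethyl}-9-borabicyclo[3.3.1]nonane | B1(C2CCCC1CCC2)CC[C@@H]1C(C)=CCCC1(C)C
F5 | step 6 | 5-{2-[(1S)-2,6,6-trimethylcyclohex-2-en-1-yl]ethyl}-2,3-dihydrofuran | O1CCC=C1CC[C@@H]1C(C)=CCCC1(C)C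
F6 | step 8 | (2Z)-2-iodobut-2-ene-1,4-diol | OC/C=C(\I)CO
F7 | step 8 | (2Z)-1,4-bis(tert-butyldimethylsilyloxy)-2-iodobut-2-ene | CC(C)(C)[Si](C)(C)OC/C=C(\I)CO[Si](C)(C)C(C)(C)C
F8 | step 8 | (3E)-4-methyl-6-[(1S)-2,6,6-trimethylcyclohex-2-en-1-yl]hex-3-en-1-ylzinc bromide | Br[Zn]CC/C=C(\C)CC[C@@H]1C(C)=CCCC1(C)C
F9 | step 8 | bis(tert-butyldimethylsilyl) ether of 21 | CC(C)(C)[Si](C)(C)OC/C=C(\CC/C=C(\C)CC[C@@H]1C(C)=CCCC1(C)C)CO[Si](C)(C)C(C)(C)C
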